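Everything rests on opening ring A by a Dötz benzannulation. In flavone numbering ring A carries oxygen at C5 and, para to it, at C8, has OMe at C7 beside C8, and is fused to the pyranone through C4a=C8a. In one operation a benzyloxycarbene of zerovalent chromium (carbene carbon = C5, bound to C4a), methoxyacetylene (C6 and C7) and one CO ligand (C8) combine, forming C5-C6, C7-C8 and C8-C8a and delivering C5 as a benzyl ether and C8 as a free phenol. The precursor is the pentacarbonylchromium benzyloxycarbene at C3 of a 6-aryl-5-benzyloxy-4-pyranone with hydrogen at C2; this pyranone is assembled by acylation and cyclisation, so every substituent is placed by construction.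

Key step: step 9

Remark on structures: ring B has to enter as the 3,5-bis(benzyloxy)-4-methoxyphenyl group (Ar below). A 3,4,5-trimethoxyphenyl building block could not be unmasked at C3' and C5' beside the methyl ethers at C7, C8 and C4', so ring B is taken from methyl 3,5-dihydroxy-4-methoxybenzoate.
Assumption: compounds 1, 4, 10 and 17 are purchased; the target has no stereocentre, and the enamine geometry of 5 is lost on cyclisation.

Step 1
Reactants: 1 methyl 3,5-dihydroxy-4-methoxybenzoate
Product: 2 methyl 3,5-bis(benzyloxy)-4-methoxybenzoate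
Conditions: BnBr (2.3 equiv), K2CO3, DMF, 60 °C
Reagents that add atoms: benzyl bromide, BrCc1ccccc1
Why: Williamson ether synthesis on the two equivalent phenols, with the methyl ester and the flanked methyl ether inert to K2CO3.

Step 2
Reactants: 2 methyl 3,5-bis(benzyloxy)-4-methoxybenzoate
Product: 3 3,5-bis(benzyloxy)-4-methoxybenzoic acid
Conditions: NaOH, THF/MeOH/H2O, 60 °C; then HCl (aq)
Reagents that add atoms: sodium hydroxide, [Na+].[OH-]
Why: Saponification of an unhindered methyl benzoate, to which benzyl and methyl aryl ethers are stable.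

Step 3
Reactants: 4 methyl 4-(benzyloxy)-3-oxobutanoate
Product: 5 methyl (2Z)-4-(benzyloxy)-2-[(dimethylamino)methylidene]-3-oxobutanoate
Conditions: Me2NCH(OMe)2 (1.2 equiv), toluene, rt
Reagents that add atoms: N,N-dimethylformamide dimethyl acetal, COC(OC)N(C)C
Why: Enaminone formation by condensation of the amide acetal with the active methylene of the β-keto ester, which installs the CH that becomes C8a with a leaving group on it.

Step 4
Reactants: 3 3,5-bis(benzyloxy)-4-methoxybenzoic acid, 5 methyl (2Z)-4-(benzyloxy)-2-[(dimethylamino)methylidene]-3-oxobutanoate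
Product: 8 methyl 6-Ar-5-(benzyloxy)-4-oxo-4H-pyran-3-carboxylate, via aroyl chloride 6 (not isolated), via C-acylated enaminone 7 (not isolated)
Conditions: (a) 3, (COCl)2, DMF (cat.), CH2Cl2, 0 °C to rt, evaporate; (b) 5 + 6, THF, −78 °C, LiN(SiMe3)2 (2.2 equiv) added slowly; (c) HCl (2 M, aq), THF, rt
Reagents that add atoms: none
Why: LiN(SiMe3)2 removes the only acidic hydrogen of 5 (the benzyloxy-bearing CH2 beside the ketone) and the enolate is C-acylated by 6 as it forms (crossed Claisen-type acylation of an enaminone anion), after which acid lets the aryl ketone enol oxygen displace dimethylamine by addition-elimination, a known 4-pyranone ring synthesis that fixes aryl at C6, OBn at C5, the ester at C3 and hydrogen at C2 without any selective C-H functionalisation.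

Step 5
Reactants: 8 methyl 6-Ar-5-(benzyloxy)-4-oxo-4H-pyran-3-carboxylate
Product: 9 6-Ar-5-(benzyloxy)-4-oxo-4H-pyran-3-carboxylic acid
Conditions: Me3SnOH (5 equiv), ClCH2CH2Cl, 80 °C; then HCl (5%, aq)
Reagents that add atoms: trimethyltin hydroxide, C[Sn](C)(C)O
Why: Tin hydroxide ester cleavage delivers hydroxide to the chelation-activated methyl ester under nearly neutral conditions, which should avoid both hydroxide attack at C2 of the pyranone and the halide-induced loss of the chelated 5-benzyl ether.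

Step 6
Reactants: 9 6-Ar-5-(benzyloxy)-4-oxo-4H-pyran-3-carboxylic acid, 10 hexacarbonylchromium, Cr(CO)6
Product: 14 tetramethylammonium pentacarbonyl{[6-Ar-5-(benzyloxy)-4-oxo-4H-pyran-3-yl]carbonyl}chromate, via Na2Cr(CO)5 11 (not isolated), via pyranone acid chloride 12 (not isolated), via sodium acylchromate 13 (not isolated)
Conditions: (a) 10, NaC10H8 (sodium naphthalenide, 2.0 equiv), THF, −78 °C; (b) 9, 1-chloro-N,N,2-trimethylprop-1-en-1-amine, CH2Cl2, 0 °C, evaporate; (c) 12 in THF added to 11, −78 to −20 °C; (d) Me4NBr, H2O (degassed), 0 °C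
Reagents that add atoms: tetramethylammonium bromide, C[N+](C)(C)C.[Br-]
Why: Nucleophilic acyl substitution of an acid chloride by the pentacarbonylchromate dianion is the established alternative to the organolithium route to acylchromates, it is fast at −78 °C so that the acid chloride should be consumed before the pyranone is touched, and it brings in the future C5 at the carboxyl oxidation level with no need for a metalated pyranone, while cation exchange gives a storable salt.

Step 7
Reactants: 14 tetramethylammonium pentacarbonyl{[6-Ar-5-(benzyloxy)-4-oxo-4H-pyran-3-yl]carbonyl}chromate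
Product: 16 pentacarbonyl{(benzyloxy)[6-Ar-5-(benzyloxy)-4-oxo-4H-pyran-3-yl]methylidene}chromium (zerovalent chromium), via acetoxycarbene complex 15 (not isolated)
Conditions: AcBr (1.05 equiv), CH2Cl2, −40 °C; BnOH (1.5 equiv), −40 to 0 °C; Ar, dark
Reagents that add atoms: benzyl alcohol, OCc1ccccc1
Why: O-acylation of the acylchromate gives a reactive acyloxycarbene that exchanges with benzyl alcohol by addition-elimination at the carbene carbon, the standard way to make Fischer alkoxycarbene complexes of alcohols that cannot be introduced with an alkylating agent.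

Step 8
Reactants: 17 chloroacetaldehyde dimethyl acetal
Product: 19 methoxyacetylene, via sodium methoxyacetylide 18 (not isolated)
Conditions: NaNH2 (3.1 equiv), NH3 (l), −33 °C; cold saturated NaCl (aq); distilled (bp about 23 °C) into tBuOMe at −78 °C
Reagents that add atoms: none
Why: Two successive β-eliminations (loss of methanol, then of HCl) with NaNH2 in liquid ammonia give the acetylide, as in the known preparation of ethoxyacetylene from the diethyl acetal, and the aqueous quench frees the volatile alkyne for immediate use.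

Step 9
Reactants: 16 pentacarbonyl{(benzyloxy)[6-Ar-5-(benzyloxy)-4-oxo-4H-pyran-3-yl]methylidene}chromium, 19 methoxyacetylene
Product: 21 2-Ar-3,5-bis(benzyloxy)-8-hydroxy-7-methoxy-4H-chromen-4-one, via arene Cr(CO)3 complex 20 (not isolated)
Conditions: 19 (5 equiv), tBuOMe (degassed), sealed tube, 55 °C, Ar; then air, MeCN, daylight, rt
Reagents that add atoms: none
Why: Proposed new method: thermal loss of one cis CO from 16 (possibly helped by transient binding of the C4 carbonyl) frees a site for methoxyacetylene, which inserts into the Cr=C5 bond with its unsubstituted carbon bonding to C5, so the new carbene carbon is the methoxy-bearing C7; CO migration to C7 then gives a chromium-bound dienylketene with C8 as ketene carbon, which closes onto C8a and tautomerises to the phenol because C8a carries a hydrogen. The closest known reaction type is the Dötz benzannulation of alkenyl(alkoxy)carbene complexes of zerovalent chromium with alkynes, including carbenes on cyclic enol ethers; a carbene on C3 of a 4-pyranone and methoxyacetylene as partner lie outside it. Ring A is closed by a thermal six-electron electrocyclisation of the metal-bound dienylketene (bond C8-C8a), after C5-C6 and C7-C8 have been formed at chromium. No stereocentre is formed. The step needs one regiochemistry of insertion, secured by the size difference between H and OMe on the alkyne and by donor stabilisation of the C7 carbene. It also needs CO uptake to win over a five-ring closure or capture of C7 by the C4 carbonyl oxygen, which the alkenyl nature of the carbene, a weakly coordinating ether solvent and excess alkyne favour but which remains the untested point.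

Step 10
Reactants: 21 2-Ar-3,5-bis(benzyloxy)-8-hydroxy-7-methoxy-4H-chromen-4-one
Product: 22 2-Ar-3,5-bis(benzyloxy)-7,8-dimethoxy-4H-chromen-4-one
Conditions: MeI (3 equiv), K2CO3, DMF, rt, Ar
Reagents that add atoms: iodomethane, CI
Why: Williamson methylation of the only free hydroxyl, run under argon so that the hydroquinone monoether is not oxidised to a quinone.

Step 11
Reactants: 22 2-Ar-3,5-bis(benzyloxy)-7,8-dimethoxy-4H-chromen-4-one
Product: 23 3,5-dihydroxy-2-(3,5-dihydroxy-4-methoxyphenyl)-7,8-dimethoxy-4H-chromen-4-one (CNP0165950.0)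
Conditions: H2 (1 atm), Pd/C (10%), EtOAc/MeOH, rt
Reagents that add atoms: none
Why: Catalytic hydrogenolysis should remove all four benzyl ethers in one operation, while the methyl ethers, the carbonyl and the C2=C3 bond of the flavonol are not reduced at 1 atm and rt.

Compound list
1 | methyl 3,5-dihydroxy-4-methoxybenzoate | COC(=O)c1cc(O)c(OC)c(O)c1 | starting material
2 | methyl 3,5-bis(benzyloxy)-4-methoxybenzoate | COC(=O)c1cc(OCc2ccccc2)c(OC)c(OCc2ccccc2)c1 | intermediate
3 | 3,5-bis(benzyloxy)-4-methoxybenzoic acid | OC(=O)c1cc(OCc2ccccc2)c(OC)c(OCc2ccccc2)c1 | intermediate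
4 | methyl 4-(benzyloxy)-3-oxobutanoate | COC(=O)CC(=O)COCc1ccccc1 | starting material
5 | methyl (2Z)-4-(benzyloxy)-2-[(dimethylamino)methylidene]-3-oxobutanoate | COC(=O)/C(=C\N(C)C)C(=O)COCc1ccccc1 | intermediate
6 | 3,5-bis(benzyloxy)-4-methoxybenzoyl chloride | ClC(=O)c1cc(OCc2ccccc2)c(OC)c(OCc2ccccc2)c1 | intermediate
7 | methyl 4-(benzyloxy)-5-[3,5-bis(benzyloxy)-4-methoxyphenyl]-2-[(dimethylamino)methylidene]-3,5-dioxopentanoate (racemic at C4, enolisable) | COC(=O)C(=CN(C)C)C(=O)C(OCc1ccccc1)C(=O)c1cc(OCc2ccccc2)c(OC)c(OCc2ccccc2)c1 | intermediate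
8 | methyl 5-(benzyloxy)-6-[3,5-bis(benzyloxy)-4-methoxyphenyl]-4-oxo-4H-pyran-3-carboxylate | COC(=O)C1=COC(=C(OCc2ccccc2)C1=O)c1cc(OCc2ccccc2)c(OC)c(OCc2ccccc2)c1 | intermediate
9 | 5-(benzyloxy)-6-[3,5-bis(benzyloxy)-4-methoxyphenyl]-4-oxo-4H-pyran-3-carboxylic acid | OC(=O)C1=COC(=C(OCc2ccccc2)C1=O)c1cc(OCc2ccccc2)c(OC)c(OCc2ccccc2)c1 | intermediate
10 | hexacarbonylchromium, Cr(CO)6 | O=C=[Cr](=C=O)(=C=O)(=C=O)(=C=O)=C=O | starting material
11 | disodium pentacarbonylchromate, Na2Cr(CO)5 | [Na+].[Na+].O=C=[Cr-2](=C=O)(=C=O)(=C=O)=C=O | intermediate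
12 | 5-(benzyloxy)-6-[3,5-bis(benzyloxy)-4-methoxyphenyl]-4-oxo-4H-pyran-3-carbonyl chloride | ClC(=O)C1=COC(=C(OCc2ccccc2)C1=O)c1cc(OCc2ccccc2)c(OC)c(OCc2ccccc2)c1 | intermediate
13 | sodium pentacarbonyl{[5-(benzyloxy)-6-[3,5-bis(benzyloxy)-4-methoxyphenyl]-4-oxo-4H-pyran-3-yl]carbonyl}chromate | [Na+].O=C=[Cr-](=C=O)(=C=O)(=C=O)(=C=O)C(=O)C1=COC(=C(OCc2ccccc2)C1=O)c1cc(OCc2ccccc2)c(OC)c(OCc2ccccc2)c1 | intermediate
14 | tetramethylammonium pentacarbonyl{[5-(benzyloxy)-6-[3,5-bis(benzyloxy)-4-methoxyphenyl]-4-oxo-4H-pyran-3-yl]carbonyl}chromate | C[N+](C)(C)C.O=C=[Cr-](=C=O)(=C=O)(=C=O)(=C=O)C(=O)C1=COC(=C(OCc2ccccc2)C1=O)c1cc(OCc2ccccc2)c(OC)c(OCc2ccccc2)c1 | intermediate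
15 | pentacarbonyl{(acetyloxy)[5-(benzyloxy)-6-[3,5-bis(benzyloxy)-4-methoxyphenyl]-4-oxo-4H-pyran-3-yl]methylidene}chromium | CC(=O)OC(=[Cr](=C=O)(=C=O)(=C=O)(=C=O)=C=O)C1=COC(=C(OCc2ccccc2)C1=O)c1cc(OCc2ccccc2)c(OC)c(OCc2ccccc2)c1 | intermediate
16 | pentacarbonyl{(benzyloxy)[5-(benzyloxy)-6-[3,5-bis(benzyloxy)-4-methoxyphenyl]-4-oxo-4H-pyran-3-yl]methylidene}chromium (zerovalent chromium) | O=C=[Cr](=C=O)(=C=O)(=C=O)(=C=O)=C(OCc1ccccc1)C1=COC(=C(OCc2ccccc2)C1=O)c1cc(OCc2ccccc2)c(OC)c(OCc2ccccc2)c1 | intermediate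
17 | chloroacetaldehyde dimethyl acetal | COC(CCl)OC | starting material
18 | sodium methoxyacetylide | [Na+].[C-]#COC | intermediate
19 | methoxyacetylene | COC#C | intermediate
20 | tricarbonylchromium complex of 21, Cr(CO)3 bound to the face of ring A | COc1cc(OCc2ccccc2)c2c(=O)c(OCc3ccccc3)c(-c3cc(OCc4ccccc4)c(OC)c(OCc4ccccc4)c3)oc2c1O.O=C=[Cr](=C=O)=C=O | intermediate
21 | 3,5-bis(benzyloxy)-2-[3,5-bis(benzyloxy)-4-methoxyphenyl]-8-hydroxy-7-methoxy-4H-chromen-4-one | COc1cc(OCc2ccccc2)c2c(=O)c(OCc3ccccc3)c(-c3cc(OCc4ccccc4)c(OC)c(OCc4ccccc4)c3)oc2c1O | intermediate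
22 | 3,5-bis(benzyloxy)-2-[3,5-bis(benzyloxy)-4-methoxyphenyl]-7,8-dimethoxy-4H-chromen-4-one | COc1cc(OCc2ccccc2)c2c(=O)c(OCc3ccccc3)c(-c3cc(OCc4ccccc4)c(OC)c(OCc4ccccc4)c3)oc2c1OC | intermediate
23 | 3,5-dihydroxy-2-(3,5-dihydroxy-4-methoxyphenyl)-7,8-dimethoxy-4H-chromen-4-one (CNP0165950.0) | COc1cc(O)c2c(=O)c(O)c(-c3cc(O)c(OC)c(O)c3)oc2c1OC | target

Total step count: 11. Longest linear sequence: 9 steps (steps 1, 2, 4, 5, 6, 7, 9, 10, 11).

Steps most likely to fail

1. Step 9. After alkyne insertion the oxygen-stabilised vinylcarbene may not take up CO and may stall, close a five-membered ring, or be captured by the nucleophilic C4 carbonyl oxygen; the alkynyl ether may also oligomerise at chromium. The fallback builds ring A from a preformed benzene ring by classical flavone chemistry; it sets out from acid 3 (as chloride 6) and returns at target 23. Acylation of purchased 1-(2-hydroxy-3,4,6-trimethoxyphenyl)ethan-1-one with 6 (pyridine, DMAP) would give 2-acetyl-3,5,6-trimethoxyphenyl 3,5-bis(benzyloxy)-4-methoxybenzoate F1. Baker–Venkataraman rearrangement (KOH, pyridine, 50 °C) would give 1-[3,5-bis(benzyloxy)-4-methoxyphenyl]-3-(2-hydroxy-3,4,6-trimethoxyphenyl)propane-1,3-dione F2. Cyclodehydration (TsOH, toluene, 80 °C) would give 2-[3,5-bis(benzyloxy)-4-methoxyphenyl]-5,7,8-trimethoxy-4H-chromen-4-one F3. Lithiation at C3 (LiN(iPr)2, THF, −78 °C), B(OMe)3 and H2O2/AcOH would give 2-[3,5-bis(benzyloxy)-4-methoxyphenyl]-3-hydroxy-5,7,8-trimethoxy-4H-chromen-4-one F4. Chelation-controlled cleavage of the peri methyl ether at C5 (MgBr2·OEt2, MeCN, 80 °C) would give 2-[3,5-bis(benzyloxy)-4-methoxyphenyl]-3,5-dihydroxy-7,8-dimethoxy-4H-chromen-4-one F5, and hydrogenolysis (H2, Pd/C) of F5 gives 23.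

2. Step 6. Electron transfer or conjugate addition from the chromate dianion to the doubly activated pyranone may compete with acyl substitution, and the pyranone carbonyl may be O-activated while the acid chloride is made. The fallback reaches the acylchromate from a carbon nucleophile instead; it sets out from acid 9 and returns at 14. Iododecarboxylation of 9 (N-iodosuccinimide, LiOAc cat., MeCN/H2O, Hunsdiecker-type) would give 3-(benzyloxy)-2-[3,5-bis(benzyloxy)-4-methoxyphenyl]-5-iodo-4H-pyran-4-one F6. Iodine-magnesium exchange (iPrMgCl·LiCl, THF, −40 °C) would give {5-(benzyloxy)-6-[3,5-bis(benzyloxy)-4-methoxyphenyl]-4-oxo-4H-pyran-3-yl}magnesium chloride F7. Addition of F7 to 10 (THF, −40 to 0 °C) would give chloromagnesium pentacarbonyl{[5-(benzyloxy)-6-[3,5-bis(benzyloxy)-4-methoxyphenyl]-4-oxo-4H-pyran-3-yl]carbonyl}chromate F8, and Me4NBr in water converts F8 into 14.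

3. Step 5. Hydroxide delivered by tin may add to C2 of the pyranone and open the ring, or cleavage of the chelated ester may be too slow at a tolerable temperature. The fallback replaces hydrolysis by a neutral deallylation; it sets out from 4 (and uses 6) and returns at 9. Transesterification of 4 (allyl alcohol, DMAP cat., toluene, reflux) would give prop-2-en-1-yl 4-(benzyloxy)-3-oxobutanoate F9. Me2NCH(OMe)2 would give prop-2-en-1-yl (2Z)-4-(benzyloxy)-2-[(dimethylamino)methylidene]-3-oxobutanoate F10. Acylation with 6 and acid cyclisation as in step 4 would give prop-2-en-1-yl 5-(benzyloxy)-6-[3,5-bis(benzyloxy)-4-methoxyphenyl]-4-oxo-4H-pyran-3-carboxylate F11, and Pd(PPh3)4 (zerovalent palladium) with PhSiH3 in CH2Cl2 at rt cleaves F11 to 9.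

Further compounds
F1 | step 9 | 2-acetyl-3,5,6-trimethoxyphenyl 3,5-bis(benzyloxy)-4-methoxybenzoate | CC(=O)c1c(OC(=O)c2cc(OCc3ccccc3)c(OC)c(OCc3ccccc3)c2)c(OC)c(OC)cc1OC
F2 | step 9 | 1-[3,5-bis(benzyloxy)-4-methoxyphenyl]-3-(2-hydroxy-3,4,6-trimethoxyphenyl)propane-1,3-dione | COc1cc(OC)c(C(=O)CC(=O)c2cc(OCc3ccccc3)c(OC)c(OCc3ccccc3)c2)c(O)c1OC
F3 | step 9 | 2-[3,5-bis(benzyloxy)-4-methoxyphenyl]-5,7,8-trimethoxy-4H-chromen-4-one | COc1cc(OC)c2c(=O)cc(-c3cc(OCc4ccccc4)c(OC)c(OCc4ccccc4)c3)oc2c1OC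
F4 | step 9 | 2-[3,5-bis(benzyloxy)-4-methoxyphenyl]-3-hydroxy-5,7,8-trimethoxy-4H-chromen-4-one | COc1cc(OC)c2c(=O)c(O)c(-c3cc(OCc4ccccc4)c(OC)c(OCc4ccccc4)c3)oc2c1OC
F5 | step 9 | 2-[3,5-bis(benzyloxy)-4-methoxyphenyl]-3,5-dihydroxy-7,8-dimethoxy-4H-chromen-4-one | COc1cc(O)c2c(=O)c(O)c(-c3cc(OCc4ccccc4)c(OC)c(OCc4ccccc4)c3)oc2c1OC
F6 | step 6 | 3-(benzyloxy)-2-[3,5-bis(benzyloxy)-4-methoxyphenyl]-5-iodo-4H-pyran-4-one | IC1=COC(=C(OCc2ccccc2)C1=O)c1cc(OCc2ccccc2)c(OC)c(OCc2ccccc2)c1
F7 | step 6 | {5-(benzyloxy)-6-[3,5-bis(benzyloxy)-4-methoxyphenyl]-4-oxo-4H-pyran-3-yl}magnesium chloride | Cl[Mg]C1=COC(=C(OCc2ccccc2)C1=O)c1cc(OCc2ccccc2)c(OC)c(OCc2ccccc2)c1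
F8 | step 6 | chloromagnesium pentacarbonyl{[5-(benzyloxy)-6-[3,5-bis(benzyloxy)-4-methoxyphenyl]-4-oxo-4H-pyran-3-yl]carbonyl}chromate | Cl[Mg+].O=C=[Cr-](=C=O)(=C=O)(=C=O)(=C=O)C(=O)C1=COC(=C(OCc2ccccc2)C1=O)c1cc(OCc2ccccc2)c(OC)c(OCc2ccccc2)c1
F9 | step 5 | prop-2-en-1-yl 4-(benzyloxy)-3-oxobutanoate | C=CCOC(=O)CC(=O)COCc1ccccc1
F10 | step 5 | prop-2-en-1-yl (2Z)-4-(benzyloxy)-2-[(dimethylamino)methylidene]-3-oxobutanoate | C=CCOC(=O)/C(=C\N(C)C)C(=O)COCc1ccccc1
F11 | step 5 | prop-2-en-1-yl 5-(benzyloxy)-6-[3,5-bis(benzyloxy)-4-methoxyphenyl]-4-oxo-4H-pyran-3-carboxylate | C=CCOC(=O)C1=COC(=C(OCc2ccccc2)C1=O)c1cc(OCc2ccccc2)c(OC)c(OCc2ccccc2)c1
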